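The data are calculated from invented constants, noise included.

**Missing constants.** No rate constant of this flask is given, so I have to make one from the earlier runs. The suspected round is this: the single-handed free catalyst binds left-handed substrate or right-handed substrate, and the partner turns the bound catalyst into product and frees the catalyst again.

| flask | left-handed substrate | right-handed substrate | partner | free catalyst | remark | time |
|---|---|---|---|---|---|---|
| Saturday's | 19 mM | 19 mM | 3 equiv | 0.2 mol% | run made earlier |  |
| Wednesday's | 44 mM | 44 mM | 3 equiv | 0.2 mol% | run made earlier |  |
| flask | 29 mM | 29 mM | 3.00 equiv | 0.2 mol% |  | 2.5 h |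

| run | time / h | left-handed product / % | right-handed product / % |
|---|---|---|---|
| Saturday's | 0.167 | 0.3 | 0.4 |
| Saturday's | 0.500 | 1.0 | 0 |
| Saturday's | 0.833 | 1.0 | 1.1 |
| Saturday's | 1.33 | 1.7 | 1.3 |
| Saturday's | 2.00 | 2.5 | 1.6 |
| Saturday's | 2.50 | 2.7 | 2.4 |
| Saturday's | 3.00 | 2.8 | 2.3 |
| Wednesday's | 0.250 | 1.4 | 0.3 |
| Wednesday's | 0.333 | 1.6 | 0.7 |
| Wednesday's | 0.500 | 2.2 | 1.0 |
| Wednesday's | 0.833 | 3.6 | 1.7 |
| Wednesday's | 1.33 | 4.0 | 3.2 |
| Wednesday's | 2.00 | 6.8 | 5.1 |
| Wednesday's | 3.00 | 8.2 | 7.2 |

(readings scatter by 0.3 percentage points)

- free catalyst is single-handed; left-handed substrate and right-handed substrate are mirror images of each other, charged as a racemate, each of them at the stated concentration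
- the numbers in the tables scatter by 0.3 percentage points (one standard deviation)
- on the list of suspects stand: free catalyst + left-handed substrate <-> catalyst intermediate A; free catalyst + right-handed substrate <-> catalyst intermediate B; partner + catalyst intermediate A -> free catalyst + left-handed product; partner + catalyst intermediate B -> free catalyst + right-handed product; left-handed product <-> right-handed product; partner + free catalyst -> spent catalyst; free catalyst <-> dormant form
- an excess is the difference of the two amounts in percent of their sum
- an excess is below zero if the other one leads

1. excess of left-handed product over right-handed product in the product at 3.0 min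
2. excess of left-handed product over right-handed product in the product at 2.5 h
3. part of the left-handed substrate and right-handed substrate charged together that has reacted at 2.5 h

**Late way.** I count the turnovers per catalyst, which are twice the reacted fraction over the loading, and divide them by the time and by charged [partner]. I assume here that the pace follows [partner]. Averaging the readings at 2.00 h and 3.00 h gives a value for 2.5 h: 5.38 /M/min on Saturday's run and 6.89 /M/min on Wednesday's. Read straight between them at 29 mM, the working constant, a turnover frequency per unit [partner], is 5.99 /M/min. Turned back, that means 7.81% reacted.

**Early way.** The readings at 0.833 h give 7.37 /M/min and 8.03 /M/min, so 7.64 /M/min for this flask and 9.97% reacted.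

**Which cheats.** The two ways part. In both earlier runs the late constant, as read, is lower than the early one, so the curves bend within the scatter of the readings, and the early way carries the earlier pace through to the end. It cheats, and I commit to 7.81%.

**The forecast.** It says 43%, 8% and 8%, in the order asked, and pictures “a moderately selective catalyst, with an initial excess of about 45%, plus product racemization”. Its conversion lies slightly above mine, and the excesses are its own reckoning.

**The result.** The flask gives 38.8%, 10.6% and 8.57%, so the forecast holds on all three. By 2.50 h, 27.4% of the catalyst charged stands as spent catalyst, which a conversion figure does not show. The working constant of this flask comes to 6.57 /M/min, nearer my late value than the early one.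

    free catalyst + left-handed substrate ⇌ catalyst intermediate A (K = 32.6 /M, k = 832 /M/min)
    free catalyst + right-handed substrate ⇌ catalyst intermediate B (K = 40.0 /M, k = 15500 /M/min)
    partner + catalyst intermediate A → free catalyst + left-handed product (k = 21.4 /M/min)
    partner + catalyst intermediate B → free catalyst + right-handed product (k = 6.90 /M/min)
    left-handed product ⇌ right-handed product (k = 0.0103 /min)
    partner + free catalyst → spent catalyst (k = 0.0821 /M/min)
    free catalyst ⇌ dormant form (K = 0.330, k = 0.0129 /min)

**Second flask.** In the neighbour flask with 1.20 equiv of partner, that constant gives 3.43% reacted. The computed result there is 3.92%.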